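(The numbers in the tables are simulated from invented constants, noise included.)

- 3 questions stand over this flask, and the two runs serve them unequally: the south run, which is this flask followed up to 40.0 min, and the east run read the substrate closely but never read the coupling partner.

| flask | substrate | coupling partner | free catalyst | second catalyst | added ligand | remark | time |
|---|---|---|---|---|---|---|---|
| south | 0.44 M (fed, over 30 s) | 1.1 equiv | 5 mol% | 1 mol% | 18 mM | the very flask that is asked about, followed so far |  |
| east | 0.44 M (fed, over 30 s) | 1.1 equiv | 3.4 mol% | 1 mol% | 18 mM | run made earlier |  |
| flask | 0.44 M (fed, over 30 s) | 1.10 equiv | 5 mol% | 1 mol% | 18 mM |  | 3.0 h |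

south run (percent of the substrate charged)

| time / min | substrate / % | target / % |
|---|---|---|
| 3.00 | 35.2 | 0.3 |
| 5.00 | 23.3 | 0 |
| 10.0 | 17.7 | 0.9 |
| 20.0 | 17.8 | 0 |
| 40.0 | 17.2 | 0 |

east run (percent of the substrate charged)

| time / h | substrate / % | target / % |
|---|---|---|
| 0.250 | 17.4 | 0.1 |
| 0.833 | 17.3 | 0 |
| 1.33 | 17.3 | 0 |
| 2.00 | 17.3 | 0.6 |
| 3.00 | 16.7 | 0.2 |

(each reading ± 0.5 percentage points)

- which holds at 3.0 h: what has brought the reaction to rest, or that it has not come to rest (all of the substrate has reacted / the coupling partner has run out first / no working catalyst is left / it is still moving / forward and back rates have come level)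
- part of the substrate gone at 3.0 h
- amount of target if the flask were left three thousand times as long, in percent of the substrate charged

- the reaction counts as stopped when no species that holds the substrate changes by six tenths of a point or more over the second half of the time

- The curve is best drawn from its end. The last 3 south readings average 17.6% at 5 mol% of free catalyst, and the 5 east readings average 17.2% at 3.4 mol%, so in these runs the level does not follow the loading, and together they give 17.3%.
- The quantity to carry is the plateau quotient, substrate gone divided by substrate left on the level, read here as 4.77, and this reckoning commits to a conversion of 82.7% at the asked time.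
- In the south run the substrate's excess over the level shrinks from 18 percentage points at 3.00 min to 6 points at 5.00 min, a reading of 1.26 min as its half-life, which puts the first slope at 0.455 min⁻¹ in fractions of the charge.
- With the feed counted as one dose at its midpoint, half of the fall is done at 1.51 min, and the knee comes before 10.0 min, where the excess is reckoned at 0.38 points against a scatter of 0.5 points.
- The target readings reach no more than 0.9%, so this reckoning leaves the other 2 questions open.
- The forecast gives forward and back rates have come level, 82.6% and 97%, holding that “this looks like a true equilibrium”.
- The flask gives the coupling partner has run out first, 83.1% and 0.462%. The coupling partner, charged at 1.10 equiv and so in excess over the substrate by the charges, stands at 0.65% of its charge at 3.00 h, beside 0.232 M of homo dimer. Splitting what is not yet target or isomer of the product, 0.406% and 3.21%, by the plateau quotient gives 83.3% conversion.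

    substrate + free catalyst ⇌ free catalyst + intermediate (K = 4.70, k = 0.350 M⁻¹ s⁻¹)
    coupling partner + second catalyst + intermediate → second catalyst + target (k = 0.660 M⁻² s⁻¹)
    target ⇌ isomer of the product (K = 8.00, k = 0.0100 s⁻¹)
    second catalyst + added ligand ⇌ idle complex, settled at all times (K = 830 M⁻¹)
    2 coupling partner → homo dimer (k = 0.00910 M⁻¹ s⁻¹)

- In the neighbour flask at 1.1 M of substrate, with 1.17% of target and 9.34% of isomer of the product, the same quotient gives 84.5%, and the computed conversion is 84.3%.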